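**Remark on the chemistry:** each ring is numbered as a benzoate (C1 bears the carboxyl carbon, C2 and C4 the oxygens, C6 the methyl group). The target has no stereocentre, so no configuration has to be set. Compounds 18 and 20 were checked atom by atom against the target and needed no correction.

## Structural features

The target is a linear tridepside. Three benzene rings A, B and C, each a 6-methylbenzoate oxygenated at C2 and C4, are joined by two aryl ester bonds: from the carboxyl of ring A to O4 of ring B, and from the carboxyl of ring B to O4 of ring C, whose own carboxyl is free. There is no stereocentre and no ring beyond the three arenes, so the problem is one of placing and distinguishing oxygen substituents. Rings B and C are orsellinate units with a free 2-hydroxyl hydrogen-bonded to the neighbouring carbonyl. Ring A has methoxy groups at C2 and C3 and a free hydroxyl at C4, that is, one oxygen more than an orsellinate, placed at C3 between the C2 and C4 oxygens. The fragile parts are the two depside esters (phenyl-type esters that exchange with alkoxides or amines once their ortho hydroxyls are free), the salicylic-type acid of ring C (it loses carbon dioxide on heating) and the trioxygenated ring A (sensitive to oxidants once its phenols are free). The real difficulty is the contiguous 2,3,4-oxygenation of ring A with three different fates, on top of telling apart five phenolic oxygens and three carboxyl groups. The key step uses the fact that C3 of ring A is ortho to both O2 and O4: this is where an orsellinate is formylated, and a formyl group held between two oxygen donors is predisposed to aryl migration in a Baeyer–Villiger oxidation, which turns the C3–CHO bond into the C3–O bond.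

## Logic of the disconnections

**22 to 21.** The four benzyl–oxygen bonds are cut (ethers at O4 of ring A, O2 of ring B and O2 of ring C, and the ester of ring C). All acidic groups are then released together under neutral conditions, so the free salicylate hydroxyls that make depside esters labile appear only in the last step. 21 has no free hydroxyl or acid and can be handled normally. The forward step must leave aryl esters alone and use a non-nucleophilic solvent.

**21 to 20 and 8.** The O–CH3 bond at O3 of ring A is cut. 20 has a single free hydroxyl, so the methylation needs no site selection. The forward step only needs a mild base that spares the esters.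

**20 to 18 (through 19).** The C3–O bond of ring A is cut and replaced by a C3–CHO bond. This turns the only ring that is not an orsellinate into a formylated orsellinate, so that all three rings trace back to 1. Placing the oxidation late means every earlier intermediate carries an acceptor group on ring A instead of an oxidation-prone phenol. The forward step demands aryl rather than hydride migration and removal of the formate without touching the depside esters.

**18 to 17 and 6.** The benzyl–O2 bond of ring C is cut. Ring C can then enter as the dihydroxy ester 15, acylated at O4 only, and no temporary group on O4 is needed. The forward step is alkylation of a chelated hydroxyl under base in the presence of hindered esters.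

**17 to 14 and 15 (through 16).** The ester bond between the ring B carbonyl and O4 of ring C is cut. It divides the molecule into an acid and a phenol, each made from 1. The forward step must activate a di-ortho-substituted acid and choose O4 over the chelated O2 of 15.

**14 to 13, and 13 to 12 and 6.** The allyl–oxygen bond of the ring B ester and the benzyl–O2 bond of ring B are cut. An allyl ester is the one carboxyl protection that can be removed beside benzyl groups, an aldehyde and an aryl ester without base. The forward deallylation needs a soft, non-basic allyl acceptor.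

**12 to 10 and 3 (through 11).** The ester bond between the ring A carbonyl and O4 of ring B is cut. Building the chain from the ring A end lets rings B and C each arrive as an unprotected 2,4-dihydroxy ester made in one step from 1. The growing chain itself occupies O4, so no O4 protecting group is ever installed or removed. The demand is the same site selection as in the previous coupling.

**10 to 9, 9 to 7 and 8, 7 to 5 and 6.** The allyl–oxygen bond, the methyl–O2 bond and the benzyl–O4 bond of ring A are cut in turn. This leads back to a dihydroxy aldehyde whose two hydroxyls differ in acidity and crowding. The forward benzylation must choose O4, and the methylation must then overcome the chelated, doubly flanked O2.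

**5 to 3 and 4.** The C3–CHO bond is cut. C3 is the most activated ring carbon, ortho to both hydroxyls. The forward step must prefer C3 over C5.

**3 to 1 and 2; 15 to 1 and 6.** The alkyl–oxygen bonds of the two esters are cut. The forward step must alkylate the carboxylate and leave both phenols free.

## Other disconnections considered

**Alternative 1:** The cut is at the two C2–O bonds of rings B and C. A tridepside A2, built with 4-hydroxy-2-methylbenzoic acid A1 as the source of rings B and C, would be hydroxylated twice ortho to its ester carbonyls to give A3. The catalyst would be a divalent ruthenium complex such as [RuCl2(p-cymene)]2 with an oxidant such as PhI(OCOCF3)2 in TFA/TFAA.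
- In its favour: A1 has one hydroxyl only, so O2 and O4 never have to be told apart and rings B and C need no benzyl ethers; this would save the two benzylations of the chosen route (steps 7 and 11), and here it is the better plan. Each directing ester has one free ortho C–H only (the other ortho carbon bears methyl), so the site is as certain as in the chosen plan.
- Against it: ester carbonyls are weak directing groups, and the ring B carbonyl belongs to an aryl ester, which is both a poorer donor and the electrophilic depside link. The strongly acidic, oxidising medium invites acyl exchange at both depside esters and at the acetate. Two C–H events must both go to completion on one advanced molecule. The new phenols and ring A are exposed to further oxidation.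
- Comparison: structurally, it spends its key step on oxygens that 1 already supplies and leaves the C3 oxygen of ring A unsolved, so ring A would still need a formylation–oxidation sequence of its own. Mechanistically, ruthenation of an electron-poor C–H is less secure than a Baeyer–Villiger migration that two ortho donors favour. In step count the two saved benzylations are offset by the separate ring A synthesis and a selective deacetylation.

**Alternative 2:** The cut is at the ester bond between rings B and C together with the C1–C6 bond of ring B. Heating dioxinone A4 would expel acetone; the acylketene A5 would be trapped by phenol A6 to give triketo ester A7, whose C2 would add to the C7 ketone, and loss of water would aromatise the new ring to A8.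
- In its favour: the hindered ring B–ring C ester forms under neutral thermal conditions without activating a di-ortho-substituted acid, which is better than the acid chloride coupling of step 10. Ring B appears with O4 free, and its later acylation at O4 in preference to the chelated O2 rests on the same principle as steps 6 and 10, so on that point the two plans are equal.
- Against it: A4 is not a catalogue compound and needs several steps, whereas 1 is already the finished ring. A7 is an aryl ester of a polyketo acid and can lose the phenol again under the basic conditions needed for the aldol closure. A6 takes four steps from 1. A8 still has a free 2-hydroxyl on ring B, which would need a further benzylation to keep the final methylation free of site selection.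
- Comparison: structurally, it builds a ring that can be bought and does not address ring A. Mechanistically, it is a cascade with more points of failure than one acylation. In step count it is longer than the chosen sequence from 3 and 15.

**Alternative 3:** The cut is at the bond from C1 of ring C to the carboxyl carbon. Bromide A10, assembled with bromophenol A9 in place of a ring C ester, would be reduced at a cathode with NiBr2(bpy) under carbon dioxide (sacrificial magnesium anode, DMF). Zerovalent nickel would insert into the C–Br bond and the reduced arylnickel species would add to carbon dioxide to give acid A11.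
- In its favour: ring C needs no carboxyl protecting group, and the final hydrogenolysis is the same as in the chosen plan, so the end games are equal. The carboxyl carbon comes from carbon dioxide and could carry an isotopic label, which the chosen plan cannot offer.
- Against it: the bromide sits between a benzyloxy and a methyl group, which slows both insertion and carboxylation. Low-valent nickel and the cathode can also attack the two aryl ester C–O bonds and the benzyl ethers, and protodebromination competes. A9 is not an orsellinic acid derivative and needs a regioselective bromination of its own.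
- Comparison: structurally, the carboxyl is already present in 1, so forming it last adds a C–C bond-forming step and saves only the one-step benzyl ester formation (step 9). Mechanistically, a reduction on a substrate full of reducible esters is less safe than a peracid oxidation to which esters and ethers are inert. In step count there is no gain.

Key step: step 12

## Route

Step 1
Reactants: 1 orsellinic acid (2,4-dihydroxy-6-methylbenzoic acid); 2 allyl bromide
Product: 3 allyl orsellinate (allyl 2,4-dihydroxy-6-methylbenzoate)
Conditions: KHCO3, DMF, rt
Reagents that add atoms: allyl bromide (compound 2), C=CCBr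
Why: O-alkylation of the carboxylate (SN2 esterification); hydrogencarbonate deprotonates only the carboxylic acid, so both phenols stay free, and room temperature avoids decarboxylation of 1.

Step 2
Reactants: 3 allyl orsellinate; 4 dichloromethyl methyl ether
Product: 5 allyl 3-formyl-2,4-dihydroxy-6-methylbenzoate
Conditions: 4 (1.2 equiv), TiCl4 (3 equiv), CH2Cl2, −10 to 0 °C; then ice-cold aq. HCl
Reagents that add atoms: dichloromethyl methyl ether (compound 4), COC(Cl)Cl; water, O
Why: Rieche formylation; titanium bound to the phenolic oxygens should deliver the chloromethoxycarbenium electrophile to C3, the carbon ortho to both hydroxyls, and the chloro ether formed is hydrolysed to the aldehyde on work-up. The new formyl group deactivates the ring against a second substitution.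

Step 3
Reactants: 5 allyl 3-formyl-2,4-dihydroxy-6-methylbenzoate; 6 benzyl bromide
Product: 7 allyl 4-(benzyloxy)-3-formyl-2-hydroxy-6-methylbenzoate
Conditions: BnBr (1.05 equiv), K2CO3 (1.1 equiv), DMF, rt
Reagents that add atoms: benzyl bromide (compound 6), BrCc1ccccc1
Why: Williamson ether synthesis; O4 (para to the ester, one ortho neighbour) is the more acidic and less crowded phenol, whereas O2 lies between the ester and the formyl group and is locked in a hydrogen bond, so one equivalent of halide should alkylate O4.

Step 4
Reactants: 7 allyl 4-(benzyloxy)-3-formyl-2-hydroxy-6-methylbenzoate; 8 methyl iodide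
Product: 9 allyl 4-(benzyloxy)-3-formyl-2-methoxy-6-methylbenzoate
Conditions: MeI (excess), K2CO3, DMF, 40 °C
Reagents that add atoms: methyl iodide (compound 8), CI
Why: Williamson methylation; O2 is now the only acidic site, the small electrophile in a dipolar aprotic solvent overcomes chelation and crowding, and the aldehyde has no α-hydrogen to enolise.

Step 5
Reactants: 9 allyl 4-(benzyloxy)-3-formyl-2-methoxy-6-methylbenzoate
Product: 10 4-(benzyloxy)-3-formyl-2-methoxy-6-methylbenzoic acid (ring A acid)
Conditions: Pd(PPh3)4 (cat.), p-TolSO2Na, THF/MeOH, rt; then aq. HCl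
Reagents that add atoms: none
Why: Tsuji–Trost deallylation; zerovalent palladium ionises the allyl ester to a π-allyl complex and the carboxylate, and the sulfinate captures the allyl group as a sulfone. No hydroxide is needed, which a di-ortho-substituted ester next to a non-enolisable aldehyde would not tolerate.

Step 6
Reactants: 10 ring A acid; 3 allyl orsellinate
Product: 12 allyl 4-{[4-(benzyloxy)-3-formyl-2-methoxy-6-methylbenzoyl]oxy}-2-hydroxy-6-methylbenzoate, via ring A acid chloride 11 (not isolated)
Conditions: (COCl)2, DMF (cat.), CH2Cl2, 0 °C to rt; evaporate; then 3 (1.1 equiv), Et3N, DMAP (cat.), CH2Cl2, 0 °C to rt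
Reagents that add atoms: none
Why: Esterification through the acid chloride (nucleophilic acyl substitution with DMAP catalysis); O4 of 3 is the free and more acidic phenol, while O2 is hydrogen-bonded to the ester carbonyl and crowded, so the bulky acyl group should go to O4 only.

Step 7
Reactants: 12 ring A–ring B didepside with free ring B 2-hydroxyl; 6 benzyl bromide
Product: 13 allyl 2-(benzyloxy)-4-{[4-(benzyloxy)-3-formyl-2-methoxy-6-methylbenzoyl]oxy}-6-methylbenzoate
Conditions: BnBr, K2CO3, DMF, 50 °C
Reagents that add atoms: benzyl bromide (compound 6), BrCc1ccccc1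
Why: Williamson benzylation of the chelated 2-hydroxyl; the only activated ester present is the ring A aryl ester, whose carbonyl is shielded by the ortho methoxy and methyl groups, and the acyl group cannot migrate from O4 to the meta-placed O2.

Step 8
Reactants: 13 allyl ester of the benzylated didepside
Product: 14 2-(benzyloxy)-4-{[4-(benzyloxy)-3-formyl-2-methoxy-6-methylbenzoyl]oxy}-6-methylbenzoic acid
Conditions: Pd(PPh3)4 (cat.), p-TolSO2Na, THF/MeOH, rt; then aq. HCl
Reagents that add atoms: none
Why: Tsuji–Trost deallylation under neutral conditions; the sulfinate is a soft nucleophile that should not attack the hindered aryl ester, the aldehyde or the benzyl ethers.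

Step 9
Reactants: 1 orsellinic acid; 6 benzyl bromide
Product: 15 benzyl orsellinate (benzyl 2,4-dihydroxy-6-methylbenzoate)
Conditions: BnBr (1.0 equiv), KHCO3, DMF, rt
Reagents that add atoms: benzyl bromide (compound 6), BrCc1ccccc1
Why: Selective O-alkylation of the carboxylate, as in step 1; the phenols are not deprotonated by hydrogencarbonate.

Step 10
Reactants: 14 didepside acid; 15 benzyl orsellinate
Product: 17 benzyl 4-{[2-(benzyloxy)-4-{[4-(benzyloxy)-3-formyl-2-methoxy-6-methylbenzoyl]oxy}-6-methylbenzoyl]oxy}-2-hydroxy-6-methylbenzoate, via didepside acid chloride 16 (not isolated)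
Conditions: (COCl)2, DMF (cat.), CH2Cl2, 0 °C to rt; evaporate; then 15 (1.1 equiv), Et3N, DMAP (cat.), CH2Cl2, 0 °C to rt
Reagents that add atoms: none
Why: Esterification through the acid chloride, with the same preference for the free O4 over the chelated O2 as in step 6; the existing aryl ester and the aldehyde are inert to oxalyl chloride at room temperature.

Step 11
Reactants: 17 tridepside with free ring C 2-hydroxyl; 6 benzyl bromide
Product: 18 benzyl 2-(benzyloxy)-4-{[2-(benzyloxy)-4-{[4-(benzyloxy)-3-formyl-2-methoxy-6-methylbenzoyl]oxy}-6-methylbenzoyl]oxy}-6-methylbenzoate (perbenzylated 3-formyl tridepside)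
Conditions: BnBr, K2CO3, DMF, 50 °C
Reagents that add atoms: benzyl bromide (compound 6), BrCc1ccccc1
Why: Williamson benzylation of the last free hydroxyl; both depside carbonyls are flanked by two ortho substituents and should resist the phenoxide and carbonate.

Step 12
Reactants: 18 perbenzylated 3-formyl tridepside
Product: 20 benzyl 2-(benzyloxy)-4-{[2-(benzyloxy)-4-{[4-(benzyloxy)-3-hydroxy-2-methoxy-6-methylbenzoyl]oxy}-6-methylbenzoyl]oxy}-6-methylbenzoate, via aryl formate 19 (not isolated)
Conditions: mCPBA (1.5 equiv), CH2Cl2, 0 °C to rt; aq. Na2S2O3/NaHCO3 wash; then KHCO3 (0.5 equiv), MeOH/THF, 0 °C to rt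
Reagents that add atoms: mCPBA (3-chloroperoxybenzoic acid), OOC(=O)c1cccc(Cl)c1
Why: Baeyer–Villiger oxidation of an aromatic aldehyde, the peracid counterpart of a Dakin oxidation that needs no free ortho hydroxyl. The peracid adds to the formyl group of ring A to give a Criegee adduct, from which C3 of ring A migrates to oxygen as 3-chlorobenzoate leaves, giving formate 19. The migrating carbon lies between the C2 methoxy and C4 benzyloxy groups and para to the C6 methyl group, so its migration should be strongly favoured over hydride shift, which would end in a carboxylic acid. No ring is closed and no stereocentre is formed. The selectivity needed is chemoselectivity: 18 has no alkene, free phenol or ketone, and its benzyl ethers and benzoate esters are inert to peracid. The formate is then the only unhindered ester, so hydrogencarbonate in methanol should remove it as methyl formate while the two depside carbonyls and the benzyl ester, each between two ortho substituents, stay intact. Excess peracid is destroyed before this cleavage so that the electron-rich phenol 20 never meets an oxidant.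

Step 13
Reactants: 20 perbenzylated tridepside with free ring A 3-hydroxyl; 8 methyl iodide
Product: 21 benzyl 2-(benzyloxy)-4-{[2-(benzyloxy)-4-{[4-(benzyloxy)-2,3-dimethoxy-6-methylbenzoyl]oxy}-6-methylbenzoyl]oxy}-6-methylbenzoate
Conditions: MeI, K2CO3, DMF, rt
Reagents that add atoms: methyl iodide (compound 8), CI
Why: Williamson methylation of the only free hydroxyl in the molecule, so no site selection is required; anhydrous carbonate at room temperature should leave the hindered esters untouched.

Step 14
Reactants: 21 perbenzylated 2,3-dimethoxy tridepside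
Product: 22 2-hydroxy-4-{[2-hydroxy-4-{[4-hydroxy-2,3-dimethoxy-6-methylbenzoyl]oxy}-6-methylbenzoyl]oxy}-6-methylbenzoic acid (target)
Conditions: H2 (1 atm), 10% Pd/C, EtOAc/THF, rt
Reagents that add atoms: none
Why: Hydrogenolysis of three aryl benzyl ethers and one benzyl ester; aryl esters, methyl ethers and the arenes are inert. The solvent is non-nucleophilic so the depside bonds, now flanked by free hydroxyls, are not exchanged, and the acid is isolated without heating to avoid decarboxylation.

## Compound list

1 | orsellinic acid (2,4-dihydroxy-6-methylbenzoic acid) | Cc1cc(O)cc(O)c1C(=O)O | starting material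
2 | allyl bromide | C=CCBr | starting material
3 | allyl 2,4-dihydroxy-6-methylbenzoate (allyl orsellinate) | Cc1cc(O)cc(O)c1C(=O)OCC=C | intermediate
4 | dichloromethyl methyl ether | COC(Cl)Cl | starting material
5 | allyl 3-formyl-2,4-dihydroxy-6-methylbenzoate | Cc1cc(O)c(C=O)c(O)c1C(=O)OCC=C | intermediate
6 | benzyl bromide | BrCc1ccccc1 | starting material
7 | allyl 4-(benzyloxy)-3-formyl-2-hydroxy-6-methylbenzoate | Cc1cc(OCc2ccccc2)c(C=O)c(O)c1C(=O)OCC=C | intermediate
8 | methyl iodide | CI | starting material
9 | allyl 4-(benzyloxy)-3-formyl-2-methoxy-6-methylbenzoate | COc1c(C=O)c(OCc2ccccc2)cc(C)c1C(=O)OCC=C | intermediate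
10 | 4-(benzyloxy)-3-formyl-2-methoxy-6-methylbenzoic acid | COc1c(C=O)c(OCc2ccccc2)cc(C)c1C(=O)O | intermediate
11 | 4-(benzyloxy)-3-formyl-2-methoxy-6-methylbenzoyl chloride (formed in the flask, not isolated) | COc1c(C=O)c(OCc2ccccc2)cc(C)c1C(=O)Cl | intermediate
12 | allyl 4-{[4-(benzyloxy)-3-formyl-2-methoxy-6-methylbenzoyl]oxy}-2-hydroxy-6-methylbenzoate | COc1c(C=O)c(OCc2ccccc2)cc(C)c1C(=O)Oc1cc(C)c(C(=O)OCC=C)c(O)c1 | intermediate
13 | allyl 2-(benzyloxy)-4-{[4-(benzyloxy)-3-formyl-2-methoxy-6-methylbenzoyl]oxy}-6-methylbenzoate | COc1c(C=O)c(OCc2ccccc2)cc(C)c1C(=O)Oc1cc(C)c(C(=O)OCC=C)c(OCc2ccccc2)c1 | intermediate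
14 | 2-(benzyloxy)-4-{[4-(benzyloxy)-3-formyl-2-methoxy-6-methylbenzoyl]oxy}-6-methylbenzoic acid | COc1c(C=O)c(OCc2ccccc2)cc(C)c1C(=O)Oc1cc(C)c(C(=O)O)c(OCc2ccccc2)c1 | intermediate
15 | benzyl 2,4-dihydroxy-6-methylbenzoate (benzyl orsellinate) | Cc1cc(O)cc(O)c1C(=O)OCc1ccccc1 | intermediate
16 | 2-(benzyloxy)-4-{[4-(benzyloxy)-3-formyl-2-methoxy-6-methylbenzoyl]oxy}-6-methylbenzoyl chloride (formed in the flask, not isolated) | COc1c(C=O)c(OCc2ccccc2)cc(C)c1C(=O)Oc1cc(C)c(C(=O)Cl)c(OCc2ccccc2)c1 | intermediate
17 | benzyl 4-{[2-(benzyloxy)-4-{[4-(benzyloxy)-3-formyl-2-methoxy-6-methylbenzoyl]oxy}-6-methylbenzoyl]oxy}-2-hydroxy-6-methylbenzoate | COc1c(C=O)c(OCc2ccccc2)cc(C)c1C(=O)Oc1cc(C)c(C(=O)Oc2cc(C)c(C(=O)OCc3ccccc3)c(O)c2)c(OCc2ccccc2)c1 | intermediate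
18 | benzyl 2-(benzyloxy)-4-{[2-(benzyloxy)-4-{[4-(benzyloxy)-3-formyl-2-methoxy-6-methylbenzoyl]oxy}-6-methylbenzoyl]oxy}-6-methylbenzoate | COc1c(C=O)c(OCc2ccccc2)cc(C)c1C(=O)Oc1cc(C)c(C(=O)Oc2cc(C)c(C(=O)OCc3ccccc3)c(OCc3ccccc3)c2)c(OCc2ccccc2)c1 | intermediate
19 | benzyl 2-(benzyloxy)-4-{[2-(benzyloxy)-4-{[4-(benzyloxy)-3-(formyloxy)-2-methoxy-6-methylbenzoyl]oxy}-6-methylbenzoyl]oxy}-6-methylbenzoate (formed in the flask, not isolated) | COc1c(OC=O)c(OCc2ccccc2)cc(C)c1C(=O)Oc1cc(C)c(C(=O)Oc2cc(C)c(C(=O)OCc3ccccc3)c(OCc3ccccc3)c2)c(OCc2ccccc2)c1 | intermediate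
20 | benzyl 2-(benzyloxy)-4-{[2-(benzyloxy)-4-{[4-(benzyloxy)-3-hydroxy-2-methoxy-6-methylbenzoyl]oxy}-6-methylbenzoyl]oxy}-6-methylbenzoate | COc1c(O)c(OCc2ccccc2)cc(C)c1C(=O)Oc1cc(C)c(C(=O)Oc2cc(C)c(C(=O)OCc3ccccc3)c(OCc3ccccc3)c2)c(OCc2ccccc2)c1 | intermediate
21 | benzyl 2-(benzyloxy)-4-{[2-(benzyloxy)-4-{[4-(benzyloxy)-2,3-dimethoxy-6-methylbenzoyl]oxy}-6-methylbenzoyl]oxy}-6-methylbenzoate | COc1c(OC)c(OCc2ccccc2)cc(C)c1C(=O)Oc1cc(C)c(C(=O)Oc2cc(C)c(C(=O)OCc3ccccc3)c(OCc3ccccc3)c2)c(OCc2ccccc2)c1 | intermediate
22 | 2-hydroxy-4-{[2-hydroxy-4-{[4-hydroxy-2,3-dimethoxy-6-methylbenzoyl]oxy}-6-methylbenzoyl]oxy}-6-methylbenzoic acid | COc1c(O)cc(C)c(C(=O)Oc2cc(C)c(C(=O)Oc3cc(C)c(C(=O)O)c(O)c3)c(O)c2)c1OC | target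

## Step count and least certain steps

Total step count: 14. Longest linear sequence: 13 steps from 1 (steps 1 to 8 and 10 to 14); step 9 is the only side branch.

**Step 12 (key step).** The most likely failure is partial methanolysis of a depside ester while the formate is being cleaved, or oxidative degradation of ring A if peracid is still present when the phenol is set free. Hydride instead of aryl migration is thought unlikely because of the two ortho oxygen donors. The fallback moves the same oxidation to the monomer stage, where no depside ester exists; it sets out from 9 and returns to the route at 21. mCPBA in CH2Cl2 should give allyl 4-(benzyloxy)-3-(formyloxy)-2-methoxy-6-methylbenzoate F1; the terminal, electron-poor alkene of the allyl ester should react far more slowly than the activated aldehyde. KHCO3 in methanol would give allyl 4-(benzyloxy)-3-hydroxy-2-methoxy-6-methylbenzoate F2, MeI/K2CO3 would give allyl 4-(benzyloxy)-2,3-dimethoxy-6-methylbenzoate F3, and deallylation as in step 5 would give 4-(benzyloxy)-2,3-dimethoxy-6-methylbenzoic acid F4. Its acid chloride, 4-(benzyloxy)-2,3-dimethoxy-6-methylbenzoyl chloride F5, would be coupled with 3 to allyl 4-{[4-(benzyloxy)-2,3-dimethoxy-6-methylbenzoyl]oxy}-2-hydroxy-6-methylbenzoate F6. This would be benzylated to allyl 2-(benzyloxy)-4-{[4-(benzyloxy)-2,3-dimethoxy-6-methylbenzoyl]oxy}-6-methylbenzoate F7 and deallylated to 2-(benzyloxy)-4-{[4-(benzyloxy)-2,3-dimethoxy-6-methylbenzoyl]oxy}-6-methylbenzoic acid F8. The acid chloride of this, 2-(benzyloxy)-4-{[4-(benzyloxy)-2,3-dimethoxy-6-methylbenzoyl]oxy}-6-methylbenzoyl chloride F9, would be coupled with 15 to benzyl 4-{[2-(benzyloxy)-4-{[4-(benzyloxy)-2,3-dimethoxy-6-methylbenzoyl]oxy}-6-methylbenzoyl]oxy}-2-hydroxy-6-methylbenzoate F10, and benzylation as in step 11 reaches 21. The step count is unchanged; the price is that the electron-rich trioxygenated ring is carried through both couplings.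

**Step 2.** Formylation at C5 (ortho to O4, para to O2) may compete with formylation at C3, because both carbons are activated by the two hydroxyls and only titanium coordination tips the balance. The fallback takes the site choice out of the reagent's hands; it sets out from 3 and returns at 7, so it also bypasses step 3. Benzylation of 3 (BnBr, K2CO3, acetone) at the non-chelated O4 should give allyl 4-(benzyloxy)-2-hydroxy-6-methylbenzoate F11. Magnesium-mediated ortho-formylation (MgCl2, Et3N, paraformaldehyde, MeCN, reflux) takes place only ortho to a free phenol, and C3 is the only such position, so 7 should result.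

**Step 3.** Alkylation may spread over O2 and O4 or run on to the dibenzyl ether, because both hydroxyls are chelated and the difference in acidity is moderate. The fallback sets out from 5 and returns at 7 without a new compound. It replaces phenoxide alkylation by a Mitsunobu etherification with benzyl alcohol, PPh3 and DIAD in THF at 0 °C. Here the neutral phenol is alkylated through a bulky alkoxyphosphonium ion, one phenoxide equivalent at a time, which should sharpen the preference for the less crowded and more acidic O4 and exclude a dianion.

**Step 11.** While the sluggish chelated hydroxyl is being alkylated at 50 °C, phenoxide or carbonate may cleave or scramble a depside ester. The fallback brings ring C in already benzylated, so that no base ever meets the tridepside and the coupling partner has a single free hydroxyl; it sets out from 15, uses 14 as the acid partner and returns at 18. Allylation of 15 (2, K2CO3, acetone) at O4 should give benzyl 4-(allyloxy)-2-hydroxy-6-methylbenzoate F12. Benzylation (BnBr, K2CO3, DMF, 60 °C) would give benzyl 4-(allyloxy)-2-(benzyloxy)-6-methylbenzoate F13, and deallylation (Pd(PPh3)4, p-TolSO2Na) would give benzyl 2-(benzyloxy)-4-hydroxy-6-methylbenzoate F14, the same compound as A6. Acylation of F14 with 16 under the conditions of step 10 gives 18 directly. This costs two more steps but also removes the choice between O2 and O4 in step 10.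

## Further compounds

F1 | step 12 | allyl 4-(benzyloxy)-3-(formyloxy)-2-methoxy-6-methylbenzoate | COc1c(OC=O)c(OCc2ccccc2)cc(C)c1C(=O)OCC=C
F2 | step 12 | allyl 4-(benzyloxy)-3-hydroxy-2-methoxy-6-methylbenzoate | COc1c(O)c(OCc2ccccc2)cc(C)c1C(=O)OCC=C
F3 | step 12 | allyl 4-(benzyloxy)-2,3-dimethoxy-6-methylbenzoate | COc1c(OC)c(OCc2ccccc2)cc(C)c1C(=O)OCC=C
F4 | step 12 | 4-(benzyloxy)-2,3-dimethoxy-6-methylbenzoic acid | COc1c(OC)c(OCc2ccccc2)cc(C)c1C(=O)O
F5 | step 12 | 4-(benzyloxy)-2,3-dimethoxy-6-methylbenzoyl chloride | COc1c(OC)c(OCc2ccccc2)cc(C)c1C(=O)Cl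
F6 | step 12 | allyl 4-{[4-(benzyloxy)-2,3-dimethoxy-6-methylbenzoyl]oxy}-2-hydroxy-6-methylbenzoate | COc1c(OC)c(OCc2ccccc2)cc(C)c1C(=O)Oc1cc(C)c(C(=O)OCC=C)c(O)c1
F7 | step 12 | allyl 2-(benzyloxy)-4-{[4-(benzyloxy)-2,3-dimethoxy-6-methylbenzoyl]oxy}-6-methylbenzoate | COc1c(OC)c(OCc2ccccc2)cc(C)c1C(=O)Oc1cc(C)c(C(=O)OCC=C)c(OCc2ccccc2)c1
F8 | step 12 | 2-(benzyloxy)-4-{[4-(benzyloxy)-2,3-dimethoxy-6-methylbenzoyl]oxy}-6-methylbenzoic acid | COc1c(OC)c(OCc2ccccc2)cc(C)c1C(=O)Oc1cc(C)c(C(=O)O)c(OCc2ccccc2)c1
F9 | step 12 | 2-(benzyloxy)-4-{[4-(benzyloxy)-2,3-dimethoxy-6-methylbenzoyl]oxy}-6-methylbenzoyl chloride | COc1c(OC)c(OCc2ccccc2)cc(C)c1C(=O)Oc1cc(C)c(C(=O)Cl)c(OCc2ccccc2)c1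
F10 | step 12 | benzyl 4-{[2-(benzyloxy)-4-{[4-(benzyloxy)-2,3-dimethoxy-6-methylbenzoyl]oxy}-6-methylbenzoyl]oxy}-2-hydroxy-6-methylbenzoate | COc1c(OC)c(OCc2ccccc2)cc(C)c1C(=O)Oc1cc(C)c(C(=O)Oc2cc(C)c(C(=O)OCc3ccccc3)c(O)c2)c(OCc2ccccc2)c1
F11 | step 2 | allyl 4-(benzyloxy)-2-hydroxy-6-methylbenzoate | Cc1cc(OCc2ccccc2)cc(O)c1C(=O)OCC=C
F0 | step 3 | none | none
F12 | step 11 | benzyl 4-(allyloxy)-2-hydroxy-6-methylbenzoate | Cc1cc(OCC=C)cc(O)c1C(=O)OCc1ccccc1
F13 | step 11 | benzyl 4-(allyloxy)-2-(benzyloxy)-6-methylbenzoate | Cc1cc(OCC=C)cc(OCc2ccccc2)c1C(=O)OCc1ccccc1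
F14 | step 11 | benzyl 2-(benzyloxy)-4-hydroxy-6-methylbenzoate | Cc1cc(O)cc(OCc2ccccc2)c1C(=O)OCc1ccccc1
A1 | alternative 1 | 4-hydroxy-2-methylbenzoic acid | Cc1cc(O)ccc1C(=O)O
A2 | alternative 1 | benzyl 4-{[4-{[4-(acetyloxy)-2,3-dimethoxy-6-methylbenzoyl]oxy}-2-methylbenzoyl]oxy}-2-methylbenzoate | COc1c(OC(C)=O)cc(C)c(C(=O)Oc2cc(C)c(C(=O)Oc3cc(C)c(C(=O)OCc4ccccc4)cc3)cc2)c1OC
A3 | alternative 1 | benzyl 4-{[4-{[4-(acetyloxy)-2,3-dimethoxy-6-methylbenzoyl]oxy}-2-hydroxy-6-methylbenzoyl]oxy}-2-hydroxy-6-methylbenzoate | COc1c(OC(C)=O)cc(C)c(C(=O)Oc2cc(C)c(C(=O)Oc3cc(C)c(C(=O)OCc4ccccc4)c(O)c3)c(O)c2)c1OC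
A4 | alternative 2 | 6-(2,4-dioxopentyl)-2,2-dimethyl-4H-1,3-dioxin-4-one | CC(=O)CC(=O)CC1=CC(=O)OC(C)(C)O1
A5 | alternative 2 | 3,5,7-trioxooct-1-en-1-one (acylketene) | CC(=O)CC(=O)CC(=O)C=C=O
A6 | alternative 2 | benzyl 2-(benzyloxy)-4-hydroxy-6-methylbenzoate | Cc1cc(O)cc(OCc2ccccc2)c1C(=O)OCc1ccccc1
A7 | alternative 2 | benzyl 2-(benzyloxy)-6-methyl-4-[(3,5,7-trioxooctanoyl)oxy]benzoate | CC(=O)CC(=O)CC(=O)CC(=O)Oc1cc(C)c(C(=O)OCc2ccccc2)c(OCc2ccccc2)c1
A8 | alternative 2 | benzyl 2-(benzyloxy)-4-[(2,4-dihydroxy-6-methylbenzoyl)oxy]-6-methylbenzoate | Cc1cc(O)cc(O)c1C(=O)Oc1cc(C)c(C(=O)OCc2ccccc2)c(OCc2ccccc2)c1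
A9 | alternative 3 | 3-(benzyloxy)-4-bromo-5-methylphenol | Cc1cc(O)cc(OCc2ccccc2)c1Br
A10 | alternative 3 | 3-(benzyloxy)-4-bromo-5-methylphenyl 2-(benzyloxy)-4-{[4-(benzyloxy)-2,3-dimethoxy-6-methylbenzoyl]oxy}-6-methylbenzoate | COc1c(OCc2ccccc2)cc(C)c(C(=O)Oc2cc(C)c(C(=O)Oc3cc(C)c(Br)c(OCc4ccccc4)c3)c(OCc3ccccc3)c2)c1OC
A11 | alternative 3 | 2-(benzyloxy)-4-{[2-(benzyloxy)-4-{[4-(benzyloxy)-2,3-dimethoxy-6-methylbenzoyl]oxy}-6-methylbenzoyl]oxy}-6-methylbenzoic acid | COc1c(OCc2ccccc2)cc(C)c(C(=O)Oc2cc(C)c(C(=O)Oc3cc(C)c(C(=O)O)c(OCc4ccccc4)c3)c(OCc3ccccc3)c2)c1OC
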